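**Retrosynthetic overview**
- The target is the cis-(1S,2S)-1-aryl-2,3-dimethyl-1,2-dihydronaphthalene. The last step only frees the ring A phenol from a silyl ether.
- Ring B is cut at C1–C2 and C3=C4. The β-carbon of (E)-2-methylbut-2-enal, made nucleophilic as a carbene-bound homoenolate, adds to the electrophilic benzylic carbon C1 of a syringyl p-quinone methide. The azolium enolate then closes C3–C4 by aldol reaction on an ortho formyl group, and the β-lactone loses CO2 to give C3=C4.
- The quinone methide comes from a benzhydryl sulfone built from two syringaldehyde units joined at C1–C8a by directed ortho-lithiation.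
- Ring order: ring A and the pendant aryl ring are bought as syringaldehyde; ring B is the only ring constructed (step 3).

Numbering used throughout (dihydronaphthalene): C1 bears the pendant aryl, C2 is CH–CH3, C3(CH3)=C4H, ring A is C4a, C5–C8, C8a.

Assumption: the (5aS,10bR) antipode of the aminoindanol triazolium salt is taken to give the (1S,2S) product; both antipodes are commercial, so the mirror-image salt is used if the sense proves reversed.

**Step 1**
Reactants: 1 syringaldehyde (4-hydroxy-3,5-dimethoxybenzaldehyde); 2 chlorotri(propan-2-yl)silane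
Product: 3 3,5-dimethoxy-4-{[tri(propan-2-yl)silyl]oxy}benzaldehyde
Conditions: iPr3SiCl (1.3 equiv), imidazole (2.5 equiv), DMF, 40 °C, 12 h
Reagents that add atoms: chlorotri(propan-2-yl)silane (2), CC(C)[Si](Cl)(C(C)C)C(C)C
Why: Imidazole-promoted O-silylation of the acidic phenol gives a hindered silyl ether that tolerates organolithiums and carbonate and removes the only acidic proton of the future ring A; no stereocenter is formed.

**Step 2**
Reactants: 3 3,5-dimethoxy-4-{[tri(propan-2-yl)silyl]oxy}benzaldehyde; 1 syringaldehyde (second unit, added as its lithium phenolate); 4 sodium 4-methylbenzenesulfinate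
Product: 8 rac-2-[(4-hydroxy-3,5-dimethoxyphenyl)(4-methylbenzenesulfonyl)methyl]-3,5-dimethoxy-4-{[tri(propan-2-yl)silyl]oxy}benzaldehyde, via lithium amino alkoxide 5 (not isolated), via ortho-lithiated amino alkoxide 6 (not isolated), via lactol 7 (not isolated)
Conditions: LiN(Me)CH2CH2NMe2 (from MeNHCH2CH2NMe2 + n-BuLi, 1.1 equiv), THF, −20 °C; n-BuLi (1.5 equiv), −20 °C, 3 h; lithium phenolate of 1 (1 + LiN(SiMe3)2, 2 equiv, THF), −40 °C to rt; then TolSO2Na (3 equiv), 1 M aq HCl to pH ≈ 2, rt, 4 h
Reagents that add atoms: sodium 4-methylbenzenesulfinate (4), Cc1ccc(cc1)S(=O)[O-].[Na+]; syringaldehyde (1), COc1cc(C=O)cc(OC)c1O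
Why: In this Comins-type directed ortho-metalation the in situ α-amino alkoxide and the adjacent methoxy group direct lithiation to the ring carbon that becomes C8a, the aryllithium adds 1,2 to the second aldehyde to form C1–C8a, and on acidification the p-hydroxybenzhydrol (lactol 7) ionises and is captured at sulfur by sulfinate (SN1 sulfonylation); the C1 centre formed is racemic and is erased in step 3.

**Step 3**
Reactants: 8 rac-2-[(4-hydroxy-3,5-dimethoxyphenyl)(4-methylbenzenesulfonyl)methyl]-3,5-dimethoxy-4-{[tri(propan-2-yl)silyl]oxy}benzaldehyde; 9 (E)-2-methylbut-2-enal (tiglic aldehyde)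
Product: 12 4-[(1S,2S)-6,8-dimethoxy-2,3-dimethyl-7-{[tri(propan-2-yl)silyl]oxy}-1,2-dihydronaphthalen-1-yl]-2,6-dimethoxyphenol, via quinone methide aldehyde 10 (not isolated), via β-lactone 11 (not isolated)
Conditions: (5aS,10bR)-2-(2,4,6-trimethylphenyl)-5a,10b-dihydro-4H,6H-indeno[2,1-b][1,2,4]triazolo[4,3-d][1,4]oxazin-2-ium chloride (C21H22ClN3O, 15 mol %), Cs2CO3 (1.3 equiv), 9 (2 equiv), 4 Å molecular sieves, THF, argon, rt, 16 h; then 50 °C, 2 h
Reagents that add atoms: (E)-2-methylbut-2-enal (9), C/C=C(\C)C=O (supplies C2, C3 and both C-methyl groups; its carbonyl carbon leaves as CO2)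
Why: Proposed new method: the chiral carbene turns enal 9 into a Breslow-type homoenolate whose β-carbon (C2, normally an acceptor carbon) adds 1,6 to the electrophilic benzylic carbon C1 of quinone methide 10 (released from 8 by base-induced loss of sulfinate), with the catalyst fixing the enal face (C2) and a synclinal open transition state fixing C1 so that aryl and methyl end up cis (1S,2S), after which the azolium enolate attacks the ortho formyl group (C3–C4 aldol), the alkoxide acylates to β-lactone 11 with release of the carbene, and the benzylic β-lactone extrudes CO2 to give C3=C4; the closest known reaction types are carbene-catalysed homoenolate 1,6-additions of enals to p-quinone methides and the homoenolate Michael/aldol/β-lactonisation/decarboxylation annulation of enals with enones.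

**Step 4**
Reactants: 12 4-[(1S,2S)-6,8-dimethoxy-2,3-dimethyl-7-{[tri(propan-2-yl)silyl]oxy}-1,2-dihydronaphthalen-1-yl]-2,6-dimethoxyphenol
Product: 13 4-[(1S,2S)-7-hydroxy-6,8-dimethoxy-2,3-dimethyl-1,2-dihydronaphthalen-1-yl]-2,6-dimethoxyphenol (CNP0141907.1; aryl and 2-methyl cis)
Conditions: Bu4NF (1.1 equiv), AcOH (1.1 equiv), THF, 0 °C, 30 min, argon
Reagents that add atoms: none
Why: Fluoride-induced cleavage of the aryl silyl ether, buffered with acetic acid so that neither phenolate nor acid can isomerise the electron-rich styrene, leaves C1 and C2 untouched.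

**Compound list**
1 | syringaldehyde (4-hydroxy-3,5-dimethoxybenzaldehyde) | COc1cc(C=O)cc(OC)c1O | starting material
2 | chlorotri(propan-2-yl)silane | CC(C)[Si](Cl)(C(C)C)C(C)C | starting material
3 | 3,5-dimethoxy-4-{[tri(propan-2-yl)silyl]oxy}benzaldehyde | COc1cc(C=O)cc(OC)c1O[Si](C(C)C)(C(C)C)C(C)C | intermediate
4 | sodium 4-methylbenzenesulfinate | Cc1ccc(cc1)S(=O)[O-].[Na+] | starting material
5 | lithium {[2-(dimethylamino)ethyl](methyl)amino}(3,5-dimethoxy-4-{[tri(propan-2-yl)silyl]oxy}phenyl)methanolate | CN(C)CCN(C)C(O[Li])c1cc(OC)c(O[Si](C(C)C)(C(C)C)C(C)C)c(OC)c1 | intermediate (not isolated)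
6 | 2-lithio derivative of 5 (lithium at the ring carbon between the amino alkoxide carbon and a methoxy group) | CN(C)CCN(C)C(O[Li])c1cc(OC)c(O[Si](C(C)C)(C(C)C)C(C)C)c(OC)c1[Li] | intermediate (not isolated)
7 | 3-(4-hydroxy-3,5-dimethoxyphenyl)-4,6-dimethoxy-5-{[tri(propan-2-yl)silyl]oxy}-1,3-dihydro-2-benzofuran-1-ol (lactol, diastereomer mixture) | OC1OC(c2cc(OC)c(O)c(OC)c2)c2c(OC)c(O[Si](C(C)C)(C(C)C)C(C)C)c(OC)cc12 | intermediate (not isolated)
8 | rac-2-[(4-hydroxy-3,5-dimethoxyphenyl)(4-methylbenzenesulfonyl)methyl]-3,5-dimethoxy-4-{[tri(propan-2-yl)silyl]oxy}benzaldehyde | Cc1ccc(cc1)S(=O)(=O)C(c1cc(OC)c(O)c(OC)c1)c1c(OC)c(O[Si](C(C)C)(C(C)C)C(C)C)c(OC)cc1C=O | intermediate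
9 | (E)-2-methylbut-2-enal (tiglic aldehyde) | C/C=C(\C)C=O | starting material
10 | 2-[(3,5-dimethoxy-4-oxocyclohexa-2,5-dien-1-ylidene)methyl]-3,5-dimethoxy-4-{[tri(propan-2-yl)silyl]oxy}benzaldehyde | COC1=CC(=Cc2c(OC)c(O[Si](C(C)C)(C(C)C)C(C)C)c(OC)cc2C=O)C=C(OC)C1=O | intermediate (not isolated)
11 | (3S,4S)-4-(4-hydroxy-3,5-dimethoxyphenyl)-5,7-dimethoxy-2a,3-dimethyl-6-{[tri(propan-2-yl)silyl]oxy}-2a,3,4,8b-tetrahydro-2H-naphtho[1,2-b]oxet-2-one (cis-fused β-lactone; the two ring-fusion centres are lost on decarboxylation) | COc1cc(cc(OC)c1O)[C@@H]1[C@H](C)C2(C)C(=O)OC2c2cc(OC)c(O[Si](C(C)C)(C(C)C)C(C)C)c(OC)c12 | intermediate (not isolated)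
12 | 4-[(1S,2S)-6,8-dimethoxy-2,3-dimethyl-7-{[tri(propan-2-yl)silyl]oxy}-1,2-dihydronaphthalen-1-yl]-2,6-dimethoxyphenol | COc1cc([C@H]2c3c(cc(OC)c(O[Si](C(C)C)(C(C)C)C(C)C)c3OC)C=C(C)[C@H]2C)cc(OC)c1O | intermediate
13 | 4-[(1S,2S)-7-hydroxy-6,8-dimethoxy-2,3-dimethyl-1,2-dihydronaphthalen-1-yl]-2,6-dimethoxyphenol | COc1cc([C@H]2c3c(cc(OC)c(O)c3OC)C=C(C)[C@H]2C)cc(OC)c1O | target

**Totals**
Total step count: 4. Longest linear sequence: 4 steps (1 → 3 → 8 → 12 → 13); the second syringaldehyde unit and tiglic aldehyde enter directly.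

**Steps most likely to fail, with fallbacks**

Step 3 is the main risk. The α-branched enal may form the homoenolate slowly, the diastereocontrol at C1 is unproven, and the acyl azolium could be intercepted by phenolate before the aldol closure. The fallback sets out from 8 and comes back at 12. Quinone methide 10 is liberated from 8 (aq NaHCO3, CH2Cl2, dried solution) and butan-2-one is added through its more substituted enamine under a chiral primary amine (9-amino-9-deoxy-epi-quinine or 9-amino-9-deoxy-epi-quinidine, C20H25N3O, whichever pseudoenantiomer delivers the (1S,2S) adduct, with CF3CO2H). This gives the keto aldehyde 2-[(1S,2S)-1-(4-hydroxy-3,5-dimethoxyphenyl)-2-methyl-3-oxobutyl]-3,5-dimethoxy-4-{[tri(propan-2-yl)silyl]oxy}benzaldehyde F1. Ring B is then closed by intramolecular McMurry coupling (TiCl4, Zn, pyridine, THF, reflux), in which low-valent titanium ketyls join the two carbonyl carbons C3 and C4 directly as the C3=C4 alkene of 12.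

Step 2 is the second risk. The C–H lithiation may be incomplete, excess n-BuLi consumes part of the electrophile, and the one-flask sulfinate capture competes with isobenzofuran formation. The fallback sets out from 3 and comes back at 6. Bromination of 3 (NBS, MeCN, rt) gives 2-bromo-3,5-dimethoxy-4-{[tri(propan-2-yl)silyl]oxy}benzaldehyde F2. Addition of LiN(Me)CH2CH2NMe2 (THF, −78 °C) gives its lithium amino alkoxide, lithium (2-bromo-3,5-dimethoxy-4-{[tri(propan-2-yl)silyl]oxy}phenyl){[2-(dimethylamino)ethyl](methyl)amino}methanolate F3. Bromine–lithium exchange with exactly one equivalent of n-BuLi at −78 °C then delivers 6 without excess base. After addition to the phenolate of 1, lactol 7 is isolated and converted to 8 in a separate operation (TolSO2Na, HCO2H–H2O).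

Step 1 is the third risk, because the hindered and rather acidic phenol of 1 may silylate sluggishly with the bulky chlorosilane. The fallback sets out from 2 and comes back at 3. The more nucleophilic commercial 4-bromo-2,6-dimethoxyphenol is silylated with 2 (imidazole, DMF) to give (4-bromo-2,6-dimethoxyphenoxy)tri(propan-2-yl)silane F4. The formyl group is then introduced afterwards by bromine–lithium exchange and formylation (n-BuLi, THF, −78 °C; then DMF), giving 3.

**Further compounds**
F1 | step 3 | 2-[(1S,2S)-1-(4-hydroxy-3,5-dimethoxyphenyl)-2-methyl-3-oxobutyl]-3,5-dimethoxy-4-{[tri(propan-2-yl)silyl]oxy}benzaldehyde | COc1cc(cc(OC)c1O)[C@@H](c1c(OC)c(O[Si](C(C)C)(C(C)C)C(C)C)c(OC)cc1C=O)[C@H](C)C(C)=O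
F2 | step 2 | 2-bromo-3,5-dimethoxy-4-{[tri(propan-2-yl)silyl]oxy}benzaldehyde | COc1cc(C=O)c(Br)c(OC)c1O[Si](C(C)C)(C(C)C)C(C)C
F3 | step 2 | lithium (2-bromo-3,5-dimethoxy-4-{[tri(propan-2-yl)silyl]oxy}phenyl){[2-(dimethylamino)ethyl](methyl)amino}methanolate | CN(C)CCN(C)C(O[Li])c1cc(OC)c(O[Si](C(C)C)(C(C)C)C(C)C)c(OC)c1Br
F4 | step 1 | (4-bromo-2,6-dimethoxyphenoxy)tri(propan-2-yl)silane | COc1cc(Br)cc(OC)c1O[Si](C(C)C)(C(C)C)C(C)C
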